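**Plan**
1. Cuts (backwards): the C17–O and C15=O oxygens (from a 16-ene), C13–C16 (ring D, enyne radical cyclization), C8–C9 together with C13–C14 (rings B and C, intramolecular Diels–Alder across the C20–O–C7 ester), C9–C10 (enolate alkylation), then C3–C4 and C1–C10 together (ring A).
2. Enabling feature: in ring A, C4 and C10 are 1,3-related through C5 and each carries an oxygenated one-carbon arm (C19, C20) cis to C6 on C5. C4–C5–C10 with the C19/C6 γ-lactone is therefore a latent 3-(carboxymethyl)butanolide whose two α-carbons (C4 next to C19, C10 next to C20) can be joined by a C3 bis-electrophile.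
3. Forward: butanolide → ring A (key step) → C10 quaternary → redox transposition of the lactone (C19=O/C6H2 to C19H2/C6=O) → rings B and C in one cycloaddition → ring D → C15 and C17 oxygens.
4. Stereochemistry: C5 from the menthyl-acetal butenolide (anti Michael addition); C4 from the enforced cis ring fusion in the key step; C10 from convex-face alkylation; C8 and C9 from the Diels–Alder reaction; C11 from Luche reduction; C13 from the bridged ring closure; C16 from exo protonation.

Key step: step 2

Numbering: ent-kaurane numbers of the target carbons are used for all intermediates (ring A = C1–C5 and C10; C18 methyl; C19 on C4; C20 on C10; C6 and C7 are the lactone carbonyls). "d-Menthyl" is (1S,2R,5S)-5-methyl-2-(propan-2-yl)cyclohexyl.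

Assumption: butenolide 1 is taken as commercial; centers that are erased later (C10 in 6 and 7, the alkene geometry of 25) are carried as mixtures and left unassigned in the SMILES.

Step 1
Reactants: 1 (5S)-5-(d-menthyloxy)furan-2(5H)-one; 2 tert-butyl acetate
Product: 4 tert-butyl 2-[(2S)-2-(d-menthyloxy)-4-methyl-5-oxooxolan-3-yl]acetate (all-trans), via lithium lactone enolate 3 (not isolated)
Conditions: LiN(iPr)2, THF, −78 °C (enolate of 2); add 1; then MeI, DMPU, −78 to −40 °C
Reagents that add atoms: iodomethane, CI
Why: Tandem Michael addition–enolate alkylation on a 5-alkoxybutenolide: the ester enolate should add to C5 anti to the menthyloxy group on the acetal carbon C6, which fixes C5, and the lactone enolate then takes methyl anti to the new arm, a C4 configuration that does not matter because C4 is enolized again in step 2.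

Step 2
Reactants: 4 tert-butyl 2-[(2S)-2-(d-menthyloxy)-4-methyl-5-oxooxolan-3-yl]acetate; 5 1,3-dibromopropane
Product: 7 tert-butyl 3-(d-menthyloxy)-7a-methyl-1-oxooctahydro-2-benzofuran-4-carboxylate (cis-fused; C10 epimers), via bromopropyl lactone enolate 6 (not isolated)
Conditions: LiN(iPr)2 (2.2 equiv), THF–DMPU, −78 °C; then 5 (1.0 equiv), −78 to 0 °C
Reagents that add atoms: none
Why: Double deprotonation gives the lactone enolate (C4) and the ester enolate (C10); the secondary, more basic ester enolate carbon C10 should displace the first bromide (C1–C10), and the fully substituted lactone enolate carbon C4 then closes ring A on the second bromide (C3–C4). The closest known reaction type is the cycloalkylation of glutarate-type bis-enolates with 1,3-dihalides (inter- then intramolecular enolate alkylation). Ring A closes 6-exo-tet. C4 is controlled by C5: the tether hangs from C10 on C5 and can reach only the enolate face syn to the C5–C10 bond, so ring A is cis-fused to the butanolide (C19 cis to C6, methyl cis to H5), and this face is also anti to the menthyloxy group on C6. C10 forms as an epimer mixture that is enolized again in step 3. The step needs C10 to react before C4 (an intermolecular first attack at C4 would go anti to the arm and could not lead to the cis-fused ring); the steric and basicity difference between the two enolate carbons and the use of one equivalent of dibromide should secure this.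

Step 3
Reactants: 7 tert-butyl 3-(d-menthyloxy)-7a-methyl-1-oxooctahydro-2-benzofuran-4-carboxylate; 8 1-bromobut-2-yne
Product: 9 tert-butyl 4-(but-2-yn-1-yl)-3-(d-menthyloxy)-7a-methyl-1-oxooctahydro-2-benzofuran-4-carboxylate
Conditions: LiN(iPr)2, THF–DMPU, −78 °C; then 8, −78 to −20 °C
Reagents that add atoms: none
Why: Alkylation of a cyclohexanecarboxylate enolate: the exocyclic C10 enolate should be attacked on the convex face of the cis-fused bicycle, anti to the C5–C6 bond and away from the axial C19 of the lactone, so that the butynyl group (C9) ends trans and the ester carbon C20 cis to C6 and C19.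

Step 4
Reactants: 9 tert-butyl 4-(but-2-yn-1-yl)-3-(d-menthyloxy)-7a-methyl-1-oxooctahydro-2-benzofuran-4-carboxylate
Product: 10 tert-butyl 1-(but-2-yn-1-yl)-2,3-bis(hydroxymethyl)-3-methylcyclohexane-1-carboxylate
Conditions: LiBH4, THF, 0 °C; crude diol taken on at once
Reagents that add atoms: none
Why: Borohydride reduction of a lactone that is also an acyl acetal: hydride opens the C19 carbonyl, the freed C6 hemiacetal loses menthol and is reduced as the aldehyde, and the hindered tert-butyl ester on the quaternary C10 should survive LiBH4 at 0 °C, with no stereocenter touched.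

Step 5
Reactants: 10 tert-butyl 1-(but-2-yn-1-yl)-2,3-bis(hydroxymethyl)-3-methylcyclohexane-1-carboxylate
Product: 11 tert-butyl 7-(but-2-yn-1-yl)-3a-methyl-1-oxooctahydro-2-benzofuran-7-carboxylate
Conditions: TEMPO (cat.), PhI(OAc)2, CH2Cl2, rt
Reagents that add atoms: none
Why: TEMPO/PhI(OAc)2 oxidative lactonization of a 1,4-diol: the less hindered C6 carbinol on the tertiary C5 is oxidized first, the neopentyl C19 hydroxyl closes the lactol and a second oxidation gives the cis-fused lactone with C6 as the carbonyl, which transposes the oxidation levels of C19 and C6 to those of the target.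

Step 6
Reactants: 11 tert-butyl 7-(but-2-yn-1-yl)-3a-methyl-1-oxooctahydro-2-benzofuran-7-carboxylate
Product: 12 7-(but-2-yn-1-yl)-3a-methyl-1-oxooctahydro-2-benzofuran-7-carboxylic acid
Conditions: CF3CO2H, CH2Cl2, 0 °C to rt
Reagents that add atoms: none
Why: Acidolysis of the tert-butyl ester with loss of 2-methylpropene frees the C20 acid without touching the lactone or the alkyne.

Step 7
Reactants: 12 7-(but-2-yn-1-yl)-3a-methyl-1-oxooctahydro-2-benzofuran-7-carboxylic acid
Product: 14 7-(but-2-yn-1-yl)-7-(hydroxymethyl)-3a-methylhexahydro-2-benzofuran-1(3H)-one, via acid chloride 13 (not isolated)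
Conditions: (COCl)2, cat. DMF, CH2Cl2, 0 °C; then NaBH4, THF–DMF, −40 °C; AcOH quench
Reagents that add atoms: none
Why: Reduction of a carboxylic acid through its acid chloride with NaBH4, which spares the lactone and the alkyne, run cold and quenched with acid so that the new C20 alkoxide does not open the neighbouring lactone.

Step 8
Reactants: 14 7-(but-2-yn-1-yl)-7-(hydroxymethyl)-3a-methylhexahydro-2-benzofuran-1(3H)-one
Product: 15 hydroxy ketone 7-(hydroxymethyl)-3a-methyl-7-(2-oxobutyl)hexahydro-2-benzofuran-1(3H)-one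
Conditions: (Ph3P)AuCl (5 mol %), AgOSO2CF3 (5 mol %), H2O, 1,4-dioxane, rt
Reagents that add atoms: water, O
Why: Hydroxyl-assisted gold-catalysed alkyne hydration: the C20 hydroxyl should deliver oxygen 5-exo-dig to the gold-activated alkyne at C11 and water completes the hydration, so the carbonyl lands on C11 only; the product rests partly as its cyclic hemiketal, which also shields the C20 hydroxyl.

Step 9
Reactants: 16 diethyl 2-(prop-2-yn-1-yl)propanedioate
Product: 17 2-(prop-2-yn-1-yl)propanedioic acid
Conditions: KOH, EtOH–H2O, rt; then HCl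
Reagents that add atoms: potassium hydroxide, [K+].[OH-]
Why: Saponification of a malonic diester to the free diacid.

Step 10
Reactants: 17 2-(prop-2-yn-1-yl)propanedioic acid
Product: 18 2-methylidenepent-4-ynoic acid
Conditions: (CH2O)n, Et2NH, EtOAc, reflux
Reagents that add atoms: formaldehyde (from paraformaldehyde), C=O
Why: Mannich-type methylenation with decarboxylation of a monosubstituted malonic acid (the Doebner variant of the Knoevenagel condensation), the standard entry to 2-substituted acrylic acids.

Step 11
Reactants: 15 hydroxy ketone 7-(hydroxymethyl)-3a-methyl-7-(2-oxobutyl)hexahydro-2-benzofuran-1(3H)-one; 18 2-methylidenepent-4-ynoic acid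
Product: 19 [3a-methyl-1-oxo-7-(2-oxobutyl)octahydro-2-benzofuran-7-yl]methyl 2-methylidenepent-4-ynoate
Conditions: EDC·HCl, DMAP, CH2Cl2, rt
Reagents that add atoms: none
Why: Steglich esterification of the neopentyl C20 hydroxyl, which draws the open hydroxy ketone out of the hemiketal equilibrium since the tertiary hemiketal hydroxyl is not acylated.

Step 12
Reactants: 19 [3a-methyl-1-oxo-7-(2-oxobutyl)octahydro-2-benzofuran-7-yl]methyl 2-methylidenepent-4-ynoate
Product: 20 [3a-methyl-1-oxo-7-(2-oxobut-3-en-1-yl)octahydro-2-benzofuran-7-yl]methyl 2-methylidenepent-4-ynoate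
Conditions: IBX, DMSO–toluene, 70 °C
Reagents that add atoms: none
Why: IBX dehydrogenation of a ketone through its enol: only the C12–C13 side can be desaturated because C10 carries no hydrogen, and the esters and the alkyne are inert to IBX.

Step 13
Reactants: 20 [3a-methyl-1-oxo-7-(2-oxobut-3-en-1-yl)octahydro-2-benzofuran-7-yl]methyl 2-methylidenepent-4-ynoate
Product: 21 {7-[(1Z)-2-(tert-butyldimethylsilyloxy)buta-1,3-dien-1-yl]-3a-methyl-1-oxooctahydro-2-benzofuran-7-yl}methyl 2-methylidenepent-4-ynoate
Conditions: TBSOTf, Et3N, CH2Cl2, −78 to 0 °C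
Reagents that add atoms: tert-butyldimethylsilyl trifluoromethanesulfonate, CC(C)(C)[Si](C)(C)OS(=O)(=O)C(F)(F)F
Why: Soft enolization of the vinyl ketone, whose only α-hydrogens are on C9, gives the 2-silyloxy-1,3-diene, expected as the Z enol ether with the bulky C10 cis to the siloxy group and therefore on the outside of the diene.

Step 14
Reactants: 21 {7-[(1Z)-2-(tert-butyldimethylsilyloxy)buta-1,3-dien-1-yl]-3a-methyl-1-oxooctahydro-2-benzofuran-7-yl}methyl 2-methylidenepent-4-ynoate
Product: 22 Diels–Alder adduct (rings B and C closed; C11 silyl enol ether; propargyl on C8)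
Conditions: toluene, BHT (cat.), sealed tube, 180 °C
Reagents that add atoms: none
Why: Intramolecular Diels–Alder reaction in which the four-atom ester tether forces C9 onto C8 and C13 onto C14: the tether carbonyl endo should give the cis-fused lactone/cyclohexene (C7 cis to C10, propargyl cis to H9) and the dienophile should approach the diene face that keeps ring C anti to the larger C5 branch on C10, which together set C8 and C9.

Step 15
Reactants: 22 Diels–Alder adduct
Product: 23 enone (C11 ketone with C12=C13)
Conditions: DDQ, 2,4,6-collidine, benzene, rt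
Reagents that add atoms: none
Why: Oxidation of the silyl enol ether to the enone with DDQ (hydride abstraction at the allylic C13, then desilylation), a dehydrosilylation of the Saegusa type chosen because it needs no palladium next to the terminal alkyne.

Step 16
Reactants: 23 enone (C11 ketone with C12=C13)
Product: 24 allylic alcohol (11-hydroxy cis to C10)
Conditions: NaBH4, CeCl3·7H2O, MeOH, −78 °C
Reagents that add atoms: none
Why: Luche reduction (1,2-selective): hydride should attack C11 on the convex face of the cis-fused bicycle, anti to the quaternary C10 on C9, which places the hydroxyl cis to C10 as in the target.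

Step 17
Reactants: 24 allylic alcohol (11-hydroxy cis to C10)
Product: 26 16-ene (bicyclo[3.2.1]octane closed; exocyclic C16=C17), via vinylstannane 25 (not isolated)
Conditions: Bu3SnH, AIBN (cat.), benzene, 80 °C; then TsOH·H2O, CH2Cl2, rt
Reagents that add atoms: none
Why: Radical cyclization of a 1,6-enyne: the stannyl radical adds to the terminal alkyne carbon C17, the vinyl radical at C16 closes 5-exo-trig onto C13 on the only face the C8 tether can reach (which sets C13), and acid then removes tin from the vinylstannane.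

Step 18
Reactants: 26 16-ene
Product: 27 15-hydroxy-16-ene
Conditions: SeO2 (cat.), tBuOOH, CH2Cl2, rt
Reagents that add atoms: tert-butyl hydroperoxide, CC(C)(C)OO
Why: Riley oxidation (SeO2 with tBuOOH) of the exocyclic alkene at its only allylic methylene, C15, with the hydroxyl expected on the exo face, a center that is erased in step 19.

Step 19
Reactants: 27 15-hydroxy-16-ene
Product: 28 15-oxo-16-ene
Conditions: MnO2, CH2Cl2, rt
Reagents that add atoms: none
Why: MnO2 oxidizes only the allylic C15 alcohol and leaves the saturated C11 alcohol untouched.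

Step 20
Reactants: 28 15-oxo-16-ene
Product: 30 target CNP0555433.1, via pinacol boronate 29 (not isolated)
Conditions: CuCl (cat.), Xantphos (cat.), NaOC(CH3)3 (cat.), B2pin2, MeOH, THF, rt; then NaBO3·4H2O, THF–H2O, 0 °C
Reagents that add atoms: sodium perborate, O=BO[O-].[Na+]
Why: Copper-catalysed conjugate borylation of the α-methylene ketone and oxidation of the C–B bond (a formal anti-Markovnikov hydration): the enolate should be protonated by methanol on the open exo face of the cyclopentanone, so that the C17 arm ends endo (syn to C12) as the target requires.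

**Compound list**
1 | (5S)-5-{[(1S,2R,5S)-5-methyl-2-(propan-2-yl)cyclohexyl]oxy}furan-2(5H)-one, the (5S)-5-(d-menthyloxy)butenolide | O=C1O[C@H](O[C@H]2C[C@@H](C)CC[C@@H]2C(C)C)C=C1 | starting material
2 | tert-butyl acetate | CC(=O)OC(C)(C)C | starting material
3 | lithium lactone enolate of the Michael adduct (CH2CO2tBu arm on C5 anti to the menthyloxy group on C6) | [Li+].[O-]C1=C[C@H](CC(=O)OC(C)(C)C)[C@@H](O[C@H]2C[C@@H](C)CC[C@@H]2C(C)C)O1 | intermediate
4 | tert-butyl 2-[(2S)-2-(d-menthyloxy)-4-methyl-5-oxooxolan-3-yl]acetate, all-trans (arm anti to menthyloxy, methyl anti to arm) | CC(C)(C)OC(=O)C[C@H]1[C@H](C)C(=O)O[C@@H]1O[C@H]2C[C@@H](C)CC[C@@H]2C(C)C | intermediate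
5 | 1,3-dibromopropane | BrCCCBr | starting material
6 | lithium lactone enolate carrying the 3-bromopropyl chain on C10 (C10 epimers) | [Li+].CC(C)(C)OC(=O)C(CCCBr)[C@H]1C(C)=C([O-])O[C@@H]1O[C@H]2C[C@@H](C)CC[C@@H]2C(C)C | intermediate
7 | tert-butyl 3-(d-menthyloxy)-7a-methyl-1-oxooctahydro-2-benzofuran-4-carboxylate, cis-fused (ring A closed; C19 cis to C6, methyl cis to H5; C10 epimers, unassigned) | C[C@@]12CCCC(C(=O)OC(C)(C)C)[C@@H]1[C@@H](O[C@H]3C[C@@H](C)CC[C@@H]3C(C)C)OC2=O | intermediate
8 | 1-bromobut-2-yne | CC#CCBr | starting material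
9 | tert-butyl 4-(but-2-yn-1-yl)-3-(d-menthyloxy)-7a-methyl-1-oxooctahydro-2-benzofuran-4-carboxylate (ester carbon C20 cis to C6 and C19, butynyl trans) | C[C@@]12CCC[C@](CC#CC)(C(=O)OC(C)(C)C)[C@@H]1[C@@H](O[C@H]3C[C@@H](C)CC[C@@H]3C(C)C)OC2=O | intermediate
10 | tert-butyl 1-(but-2-yn-1-yl)-2,3-bis(hydroxymethyl)-3-methylcyclohexane-1-carboxylate (ester and both CH2OH groups on one face) | C[C@@]1(CO)CCC[C@](CC#CC)(C(=O)OC(C)(C)C)[C@@H]1CO | intermediate
11 | tert-butyl 7-(but-2-yn-1-yl)-3a-methyl-1-oxooctahydro-2-benzofuran-7-carboxylate (γ-lactone of the target: C6 carbonyl, O–C19; cis-fused; C20 cis to C6) | C[C@@]12CCC[C@](CC#CC)(C(=O)OC(C)(C)C)[C@@H]1C(=O)OC2 | intermediate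
12 | 7-(but-2-yn-1-yl)-3a-methyl-1-oxooctahydro-2-benzofuran-7-carboxylic acid | C[C@@]12CCC[C@](CC#CC)(C(=O)O)[C@@H]1C(=O)OC2 | intermediate
13 | acid chloride of 12 | C[C@@]12CCC[C@](CC#CC)(C(=O)Cl)[C@@H]1C(=O)OC2 | intermediate
14 | 7-(but-2-yn-1-yl)-7-(hydroxymethyl)-3a-methylhexahydro-2-benzofuran-1(3H)-one | C[C@@]12CCC[C@](CC#CC)(CO)[C@@H]1C(=O)OC2 | intermediate
15 | 7-(hydroxymethyl)-3a-methyl-7-(2-oxobutyl)hexahydro-2-benzofuran-1(3H)-one (open form of the hemiketal) | C[C@@]12CCC[C@](CC(=O)CC)(CO)[C@@H]1C(=O)OC2 | intermediate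
16 | diethyl 2-(prop-2-yn-1-yl)propanedioate | CCOC(=O)C(CC#C)C(=O)OCC | starting material
17 | 2-(prop-2-yn-1-yl)propanedioic acid | OC(=O)C(CC#C)C(=O)O | intermediate
18 | 2-methylidenepent-4-ynoic acid | C=C(CC#C)C(=O)O | intermediate
19 | [3a-methyl-1-oxo-7-(2-oxobutyl)octahydro-2-benzofuran-7-yl]methyl 2-methylidenepent-4-ynoate | C[C@@]12CCC[C@](CC(=O)CC)(COC(=O)C(=C)CC#C)[C@@H]1C(=O)OC2 | intermediate
20 | [3a-methyl-1-oxo-7-(2-oxobut-3-en-1-yl)octahydro-2-benzofuran-7-yl]methyl 2-methylidenepent-4-ynoate | C[C@@]12CCC[C@](CC(=O)C=C)(COC(=O)C(=C)CC#C)[C@@H]1C(=O)OC2 | intermediate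
21 | {7-[(1Z)-2-(tert-butyldimethylsilyloxy)buta-1,3-dien-1-yl]-3a-methyl-1-oxooctahydro-2-benzofuran-7-yl}methyl 2-methylidenepent-4-ynoate | C[C@@]12CCC[C@](/C=C(\O[Si](C)(C)C(C)(C)C)C=C)(COC(=O)C(=C)CC#C)[C@@H]1C(=O)OC2 | intermediate
22 | Diels–Alder adduct: ring A γ-lactone spiro-linked at C10 to the δ-lactone (ring B), which is cis-fused to the cyclohexene silyl enol ether (ring C, C11–OTBS, C11=C12); propargyl on C8 cis to H9 | C[C@@]12CCC[C@]3(COC(=O)[C@@]4(CC#C)CCC=C(O[Si](C)(C)C(C)(C)C)[C@H]43)[C@@H]1C(=O)OC2 | intermediate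
23 | enone of 22: C11 ketone, C12=C13 | C[C@@]12CCC[C@]3(COC(=O)[C@@]4(CC#C)CC=CC(=O)[C@H]43)[C@@H]1C(=O)OC2 | intermediate
24 | allylic alcohol: 11-hydroxy (cis to C10), C12=C13 | C[C@@]12CCC[C@]3(COC(=O)[C@@]4(CC#C)CC=C[C@@H](O)[C@H]43)[C@@H]1C(=O)OC2 | intermediate
25 | vinylstannane: bicyclo[3.2.1]octane closed (C13–C16), C16=C17H–SnBu3 (E/Z mixture) | C[C@@]12CCC[C@]3(COC(=O)[C@@]45C[C@@H](C[C@@H](O)[C@H]43)C(=C[Sn](CCCC)(CCCC)CCCC)C5)[C@@H]1C(=O)OC2 | intermediate
26 | 16-ene: 11-hydroxy bis-lactone with exocyclic C16=C17 methylene | C[C@@]12CCC[C@]3(COC(=O)[C@@]45C[C@@H](C[C@@H](O)[C@H]43)C(=C)C5)[C@@H]1C(=O)OC2 | intermediate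
27 | 15-hydroxy-16-ene (hydroxyl exo) | C[C@@]12CCC[C@]3(COC(=O)[C@@]45C[C@@H](C[C@@H](O)[C@H]43)C(=C)[C@@H]5O)[C@@H]1C(=O)OC2 | intermediate
28 | 15-oxo-16-ene (11-hydroxy α-methylene cyclopentanone) | C[C@@]12CCC[C@]3(COC(=O)[C@@]45C[C@@H](C[C@@H](O)[C@H]43)C(=C)C5=O)[C@@H]1C(=O)OC2 | intermediate
29 | C17 pinacol boronate of the 15-ketone (H16 exo) | C[C@@]12CCC[C@]3(COC(=O)[C@@]45C[C@@H](C[C@@H](O)[C@H]43)[C@@H](CB6OC(C)(C)C(C)(C)O6)C5=O)[C@@H]1C(=O)OC2 | intermediate
30 | target CNP0555433.1 | C[C@@]12CCC[C@]3(COC(=O)[C@@]45C[C@@H](C[C@@H](O)[C@H]43)[C@@H](CO)C5=O)[C@@H]1C(=O)OC2 | target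

**Totals**
Total step count: 20. Longest linear sequence: 18 steps (steps 1–8 and 11–20; steps 9–10 make the acid 18).

**Steps most likely to fail**

Step 2 (key step). The lactone enolate may be alkylated first, anti to the arm, so that ring A cannot close cis; the dibromide may also link two molecules or suffer elimination. Fallback from 1, back at 7: the C1–C10 bond is placed in the nucleophile. The lithium enolate of commercial tert-butyl 5-chloropentanoate (ClCCCCC(=O)OC(C)(C)C) adds to 1 and MeI traps the lactone enolate to give the chloro lactone F1. One equivalent of LiN(iPr)2 then forms only the more acidic lactone enolate, which closes ring A by 6-exo-tet alkylation to give 7.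

Step 14. The cycloaddition may be slow because the tether enforces a regiochemistry opposed to the polarization of the siloxy diene, and the endo/exo or facial selectivity may be poor. Fallback from 15, back at 22: 15 is esterified with propiolic acid to the ynoate F2, dehydrogenated with IBX to the vinyl ketone F3 and silylated to the siloxy diene F4. The linear, more reactive ynoate has no endo/exo choice and should cyclize at lower temperature to the cyclohexadiene lactone F5. Conjugate reduction of the unsaturated lactone with LiBH(sBu)3, then alkylation of the lactone enolate with propargyl bromide on the convex face (anti to C10), installs the C8 quaternary center and gives 22.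

Step 12. Dehydrogenation of the acyclic ethyl ketone may stall or over-oxidize, and the vinyl ketone may polymerize at 70 °C. Fallback from 15, back at 20: before esterification, 15 is treated with LiN(iPr)2 (2.2 equiv) and PhSeBr to give the α-phenylselanyl ketone F6 through the less hindered C12 enolate. Oxidation with H2O2 and syn elimination at 0 °C give the hydroxy vinyl ketone F7, and esterification with 18 as in step 11 gives 20.

**Further compounds**
F1 | step 2 | tert-butyl 5-chloro-2-[(2S)-2-(d-menthyloxy)-4-methyl-5-oxooxolan-3-yl]pentanoate (C10 epimers) | CC(C)(C)OC(=O)C(CCCCl)[C@H]1[C@H](C)C(=O)O[C@@H]1O[C@H]2C[C@@H](C)CC[C@@H]2C(C)C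
F2 | step 14 | [3a-methyl-1-oxo-7-(2-oxobutyl)octahydro-2-benzofuran-7-yl]methyl prop-2-ynoate | C[C@@]12CCC[C@](CC(=O)CC)(COC(=O)C#C)[C@@H]1C(=O)OC2
F3 | step 14 | [3a-methyl-1-oxo-7-(2-oxobut-3-en-1-yl)octahydro-2-benzofuran-7-yl]methyl prop-2-ynoate | C[C@@]12CCC[C@](CC(=O)C=C)(COC(=O)C#C)[C@@H]1C(=O)OC2
F4 | step 14 | {7-[(1Z)-2-(tert-butyldimethylsilyloxy)buta-1,3-dien-1-yl]-3a-methyl-1-oxooctahydro-2-benzofuran-7-yl}methyl prop-2-ynoate | C[C@@]12CCC[C@](/C=C(\O[Si](C)(C)C(C)(C)C)C=C)(COC(=O)C#C)[C@@H]1C(=O)OC2
F5 | step 14 | cyclohexadiene lactone (C8=C14 unsaturated δ-lactone, C11 silyl enol ether, C9 set) | C[C@@]12CCC[C@]3(COC(=O)C4=CCC=C(O[Si](C)(C)C(C)(C)C)[C@H]43)[C@@H]1C(=O)OC2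
F6 | step 12 | 7-(hydroxymethyl)-3a-methyl-7-[2-oxo-3-(phenylselanyl)butyl]hexahydro-2-benzofuran-1(3H)-one (C12 epimers) | C[C@@]12CCC[C@](CC(=O)C(C)[Se]c3ccccc3)(CO)[C@@H]1C(=O)OC2
F7 | step 12 | 7-(hydroxymethyl)-3a-methyl-7-(2-oxobut-3-en-1-yl)hexahydro-2-benzofuran-1(3H)-one | C[C@@]12CCC[C@](CC(=O)C=C)(CO)[C@@H]1C(=O)OC2
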